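**Plan**
1. The retrosynthesis first cuts the O–CH3 bond at C2'. It then cuts the C1'–C2' and C5'–C6' bonds of the 2,4-dimethoxyphenyl ring, which opens that ring to a terminal alkynyl ketone (C1', C6') and a four-carbon ketene-acetal diene (C2'–C5').
2. The enabling feature is that this ring carries oxygen at C2' and C4', ortho and para to the ketone-bearing C1', the alternating pattern of an acetoacetate-derived diene. The ring also hangs on the acyl enol ether O2–C3=C4 of the 1H-isochromene, which, with its oxidisable C1 methylene, is better served by a neutral thermal ring synthesis than by Friedel–Crafts acylation.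
3. The further cuts are C(=O)–C1' (acetylide on a Weinreb amide), C3–C(=O) (Pd aminocarbonylation of a lactone enol triflate), and C1–C8a with C1–O2 (formaldehyde on homoveratric acid).
4. In the forward direction the dimethoxybenzene ring is bought and the pyran ring closes in step 1. It gains its C3=C4 bond in step 2, and the side chain grows at C3 in steps 3 and 4. The second benzene ring is built in step 6 and O-methylation ends the route.
5. There is no stereochemistry to set. The transient stereocentres of two unisolated adducts are erased within the step that forms them.

Key step: step 6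

Remark: the target has no stereocentre and its only C=C bond outside the arenes is endocyclic, so it is achiral and "single enantiomer" calls for no stereocontrol.

**Step 1**
Reactants: 1 homoveratric acid (3,4-dimethoxyphenylacetic acid); 2 formaldehyde
Product: 3 6,7-dimethoxyisochroman-3-one (6,7-dimethoxy-1,4-dihydro-3H-isochromen-3-one)
Conditions: 37% aq. CH2O, conc. HCl, AcOH, 90 °C
Reagents that add atoms: none
Why: Acid-promoted hydroxymethylation (Blanc-type electrophilic aromatic substitution) should occur at the ring position para to the 3-methoxy group and ortho to the acetic acid chain, and the benzylic alcohol lactonises in situ, a classical way to this lactone.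

**Step 2**
Reactants: 3 6,7-dimethoxyisochroman-3-one
Product: 5 6,7-dimethoxy-1H-isochromen-3-yl trifluoromethanesulfonate, via potassium lactone enolate 4 (not isolated)
Conditions: KHMDS (commercial solution), THF, −78 °C; then Comins' reagent, −78 → −30 °C; cold basic wash, plug of Et3N-deactivated SiO2, used at once
Reagents that add atoms: Comins' reagent, N-(5-chloropyridin-2-yl)bis(trifluoromethanesulfonimide), Clc1ccc(nc1)N(S(=O)(=O)C(F)(F)F)S(=O)(=O)C(F)(F)F
Why: The C4 protons are both benzylic and alpha to the lactone carbonyl, so the enolate should form cleanly and be sulfonylated on oxygen by the N-triflyl donor (formation of a lactone-derived enol triflate, i.e. a ketene acetal triflate), the new C3=C4 bond being conjugated with the arene.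

**Step 3**
Reactants: 5 6,7-dimethoxy-1H-isochromen-3-yl trifluoromethanesulfonate
Product: 6 N,6,7-trimethoxy-N-methyl-1H-isochromene-3-carboxamide (the Weinreb amide at C3)
Conditions: Pd(OAc)2 (5 mol %), Xantphos (5 mol %), CO (1 atm), MeNH(OMe)·HCl, Et3N, THF, rt
Reagents that add atoms: carbon monoxide, [C-]#[O+]; N,O-dimethylhydroxylamine hydrochloride, CNOC.Cl
Why: In this palladium-catalysed aminocarbonylation, oxidative addition into C3–OTf, CO insertion and capture of the acyl-palladium by the hydroxylamine should form the C3–C(=O) bond and the Weinreb amide in one operation, a reaction type established for lactone- and lactam-derived enol triflates at room temperature with a wide-bite-angle ligand.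

**Step 4**
Reactants: 6 N,6,7-trimethoxy-N-methyl-1H-isochromene-3-carboxamide; 7 ethynylmagnesium bromide
Product: 9 1-(6,7-dimethoxy-1H-isochromen-3-yl)prop-2-yn-1-one, via chelated bromomagnesium tetrahedral adduct 8 (not isolated)
Conditions: 7 (0.5 M in THF, 2.5 equiv), THF, −20 → 0 °C; inverse quench into cold 1 M aq. HCl/Et2O
Reagents that add atoms: none
Why: In this Weinreb ketone synthesis the acetylide adds once to the amide carbonyl to give the magnesium chelate 8 (the bromomagnesium alkoxide that bears the ethynyl, methoxy(methyl)amino and isochromen-3-yl groups on one carbon), which lasts until the quench so that no tertiary alcohol forms, the weakly basic alkynyl Grignard reagent leaves C4 and the C1 methylene alone, and the short, cold acidic quench keeps the released N,O-dimethylhydroxylamine protonated so that it cannot add to the terminal ynone.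

**Step 5**
Reactants: 10 methyl (E)-3-methoxybut-2-enoate
Product: 12 (1Z)-1,3-dimethoxy-1-(trimethylsilyloxy)buta-1,3-diene (ketene-acetal geometry immaterial), via lithium dienolate 11 (not isolated)
Conditions: LDA (commercial solution), THF, −78 °C; then TMSCl, −78 °C → rt; pentane, filtration, bulb-to-bulb distillation
Reagents that add atoms: chlorotrimethylsilane, C[Si](C)(C)Cl
Why: Kinetic gamma-deprotonation of the methyl group, which lies cis to the ester, followed by O-silylation of the dienolate (silyl ketene acetal formation) is the standard preparation of this Brassard-type diene.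

**Step 6**
Reactants: 9 1-(6,7-dimethoxy-1H-isochromen-3-yl)prop-2-yn-1-one; 12 (1Z)-1,3-dimethoxy-1-(trimethylsilyloxy)buta-1,3-diene
Product: 15 (2-hydroxy-4-methoxyphenyl)(6,7-dimethoxy-1H-isochromen-3-yl)methanone, via cyclohexa-1,4-diene cycloadduct 13 (not isolated), via aryl trimethylsilyl ether 14 (not isolated)
Conditions: 12 (2.5 equiv), BHT (cat.), toluene, rt → 80 °C; then THF/10% aq. citric acid, rt
Reagents that add atoms: none
Why: The three oxygen donors polarise the diene so that its unsubstituted CH2 terminus is nucleophilic and bonds to the terminal, beta carbon of the ynone (future C5'–C6') slightly ahead of bonding between the ketene-acetal carbon and the alpha carbon (future C1'–C2'), a concerted but strongly asynchronous normal-electron-demand [4+2] cycloaddition that gives 13. Adduct 13 holds a doubly allylic mixed ketal and a doubly allylic CH2, so it should expel methanol on warming to give 14, whose O–Si bond is cleaved by the mild aqueous acid to leave phenol 15, hydrogen-bonded to the ketone. The closest known reaction type is the Diels–Alder cycloaromatisation of 1,3-dioxygenated silyl ketene acetal dienes with acetylenic ketones and esters to give resorcinol derivatives. The one ring formed, the carbocycle C1'–C6', closes in the intermolecular [4+2] mode with both sigma bonds made in the same step (in the stepwise limit, a vinylogous Mukaiyama–Michael addition followed by attack of the allenolate carbon on the silyloxycarbenium carbon). No stereocentre survives, since the ketal carbon of 13 is the only one formed and it is erased on aromatisation, which also makes the geometry of 12 irrelevant. The step needs regioselectivity (OH ortho, OMe para to the ketone), secured by the matched polarisation of diene and ynone, and chemoselectivity for the alkyne, secured because the alkyne is terminal and unhindered, the C3=C4 alkene is trisubstituted, donor-substituted and styrene-conjugated, and no Lewis acid is present to activate the ketone C=O.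

**Step 7**
Reactants: 15 (2-hydroxy-4-methoxyphenyl)(6,7-dimethoxy-1H-isochromen-3-yl)methanone
Product: 16 (2,4-dimethoxyphenyl)(6,7-dimethoxy-1H-isochromen-3-yl)methanone (target)
Conditions: MeI, K2CO3, DMF, rt, N2
Reagents that add atoms: iodomethane, CI
Why: In this Williamson-type O-methylation, carbonate in a dipolar aprotic solvent should break the hydrogen bond to the ketone and the phenoxide is alkylated by MeI, conditions too mild to touch the acyl enol ether or the C1 methylene.

**Compound list**
1 | homoveratric acid (3,4-dimethoxyphenylacetic acid) | COc1ccc(CC(=O)O)cc1OC | starting material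
2 | formaldehyde | C=O | starting material
3 | 6,7-dimethoxyisochroman-3-one | COc1cc2c(cc1OC)COC(=O)C2 | intermediate
4 | potassium 6,7-dimethoxy-1H-isochromen-3-olate (lactone enolate, formed in the flask) | [K+].[O-]C1=Cc2cc(OC)c(OC)cc2CO1 | intermediate
5 | 6,7-dimethoxy-1H-isochromen-3-yl trifluoromethanesulfonate | O=S(=O)(OC1=Cc2cc(OC)c(OC)cc2CO1)C(F)(F)F | intermediate
6 | N,6,7-trimethoxy-N-methyl-1H-isochromene-3-carboxamide | CON(C)C(=O)C1=Cc2cc(OC)c(OC)cc2CO1 | intermediate
7 | ethynylmagnesium bromide | C#C[Mg]Br | starting material
8 | bromomagnesium 1-(6,7-dimethoxy-1H-isochromen-3-yl)-1-[methoxy(methyl)amino]prop-2-yn-1-olate (chelated tetrahedral adduct, racemic, formed in the flask) | C#CC(O[Mg]Br)(N(C)OC)C1=Cc2cc(OC)c(OC)cc2CO1 | intermediate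
9 | 1-(6,7-dimethoxy-1H-isochromen-3-yl)prop-2-yn-1-one | C#CC(=O)C1=Cc2cc(OC)c(OC)cc2CO1 | intermediate
10 | methyl (E)-3-methoxybut-2-enoate | CO/C(C)=C/C(=O)OC | starting material
11 | lithium 1,3-dimethoxybuta-1,3-dien-1-olate (dienolate, formed in the flask) | C=C(OC)/C=C(/OC)[O-].[Li+] | intermediate
12 | (1Z)-1,3-dimethoxy-1-(trimethylsilyloxy)buta-1,3-diene | C=C(OC)/C=C(/OC)O[Si](C)(C)C | intermediate
13 | [4,6-dimethoxy-6-(trimethylsilyloxy)cyclohexa-1,4-dien-1-yl](6,7-dimethoxy-1H-isochromen-3-yl)methanone (racemic, formed in the flask) | COC1=CC(OC)(O[Si](C)(C)C)C(C(=O)C2=Cc3cc(OC)c(OC)cc3CO2)=CC1 | intermediate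
14 | [4-methoxy-2-(trimethylsilyloxy)phenyl](6,7-dimethoxy-1H-isochromen-3-yl)methanone (formed in the flask) | COc1ccc(C(=O)C2=Cc3cc(OC)c(OC)cc3CO2)c(O[Si](C)(C)C)c1 | intermediate
15 | (2-hydroxy-4-methoxyphenyl)(6,7-dimethoxy-1H-isochromen-3-yl)methanone | COc1ccc(C(=O)C2=Cc3cc(OC)c(OC)cc3CO2)c(O)c1 | intermediate
16 | (2,4-dimethoxyphenyl)(6,7-dimethoxy-1H-isochromen-3-yl)methanone | COc1ccc(C(=O)C2=Cc3cc(OC)c(OC)cc3CO2)c(OC)c1 | target

Total step count: 7. Longest linear sequence: 6 steps (1, 2, 3, 4, 6, 7). Step 5 is the one-step side branch to the diene.

**Steps most likely to fail**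

Step 2. The ketene acetal triflate may revert to the lactone by protonation at C4 and hydrolysis during work-up or on silica, or it may be consumed by free amine before palladium inserts in step 3. The fallback sets out from lactone 3 and comes back at Weinreb amide 6. Enolate 4 would be trapped with diphenyl chlorophosphate (THF/DMPU, −78 °C) as 6,7-dimethoxy-1H-isochromen-3-yl diphenyl phosphate F1, a ketene acetal phosphate that should stand water and chromatography. As a slower electrophile it would be carbonylated hot with a neutral nucleophile (Pd(PPh3)4, CO, MeOH, Et3N, DMF, 60 °C) to methyl 6,7-dimethoxy-1H-isochromene-3-carboxylate F2. The ester would then be converted with MeNH(OMe)·HCl/i-PrMgCl (THF, −20 °C) into 6.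

Step 6. Vinylogous Michael addition without ring closure, protodesilylation of the diene by the liberated methanol, or oligomerisation of the terminal ynone may outrun the cycloaddition. The fallback sets out from Weinreb amide 6 and comes back at target 16, by-passing 9, 12 and 15. The dimethoxyphenyl ring would be brought in ready-made with commercial 2,4-dimethoxyphenylmagnesium bromide (THF, −20 → 0 °C). This should stop at the chelated tetrahedral adduct, bromomagnesium (2,4-dimethoxyphenyl)(6,7-dimethoxy-1H-isochromen-3-yl)[methoxy(methyl)amino]methanolate F3, and give 16 on a cold acidic quench. The price is exposure of the enol ether amide to a harder and more basic organometallic than in step 4.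

Step 4. The liberated N,O-dimethylhydroxylamine may add in conjugate fashion to the terminal ynone at the quench, or the ynone may oligomerise under the basic conditions. The fallback sets out from 6 and comes back at 9 by changing the oxidation level. DIBAL-H (THF, −78 °C) should give 6,7-dimethoxy-1H-isochromene-3-carbaldehyde F4, from which the amine is washed away before any alkyne is present. Addition of 7 (THF, −78 → 0 °C) should give racemic 1-(6,7-dimethoxy-1H-isochromen-3-yl)prop-2-yn-1-ol F5. Activated MnO2 (CH2Cl2, rt) should then oxidise this allylic and propargylic alcohol to 9 under neutral conditions.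

**Further compounds**
F1 | step 2 | 6,7-dimethoxy-1H-isochromen-3-yl diphenyl phosphate | O=P(OC1=Cc2cc(OC)c(OC)cc2CO1)(Oc1ccccc1)Oc1ccccc1
F2 | step 2 | methyl 6,7-dimethoxy-1H-isochromene-3-carboxylate | COC(=O)C1=Cc2cc(OC)c(OC)cc2CO1
F3 | step 6 | bromomagnesium (2,4-dimethoxyphenyl)(6,7-dimethoxy-1H-isochromen-3-yl)[methoxy(methyl)amino]methanolate (racemic) | COc1ccc(C(O[Mg]Br)(N(C)OC)C2=Cc3cc(OC)c(OC)cc3CO2)c(OC)c1
F4 | step 4 | 6,7-dimethoxy-1H-isochromene-3-carbaldehyde | O=CC1=Cc2cc(OC)c(OC)cc2CO1
F5 | step 4 | 1-(6,7-dimethoxy-1H-isochromen-3-yl)prop-2-yn-1-ol (racemic) | C#CC(O)C1=Cc2cc(OC)c(OC)cc2CO1
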